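I decide to read gamma against midnight, the hot simulated run, since the two flasks stand near each other in temperature, 40 °C and 32 °C, while midnight has the larger charge, 26 mM against 12 mM.

| setting | summer | midnight | zeta | eta | gamma |
|---|---|---|---|---|---|
| starting material | 17 mM | 26 mM | 12 mM | 12 mM | 12 mM |
| temperature | 10 °C | 32 °C | 20 °C | 0 °C | 40 °C |
| remark | run made earlier | run made earlier |  |  |  |
| time |  |  | 6.0 min | 6.0 min | 6.0 min |

- summer (time / min: ring / %): 0.833: 5.8; 1.33: 6.7; 2.50: 9.5; 5.00: 13.8; 10.0: 17.1
- midnight (time / min: ring / %): 0.667: 22.4; 1.33: 26.7; 2.00: 27.5; 3.00: 27.8

(each reading ± 1 percentage point)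

- what was read earlier has a scatter of 1 percentage point, one standard deviation
- a reading or a percentage of ring counts all its forms, free or not

- the best flask by amount of ring, in percent of the starting material charged; "all alike" if 1.5 percentage points covers them all (zeta / eta / gamma / all alike)
- amount of ring at the end, in percent of the starting material charged, zeta
- amount of ring at the end, in percent of the starting material charged, eta
- amount of ring at the end, in percent of the starting material charged, gamma

Midnight climbs and then stands: ring reads 27.5% at 2.00 min and 27.8% at 3.00 min, a step smaller than the scatter of 1 percentage point. I suppose that ring closes from one molecule of starting material while a rival path needs two, so that the ratio of ring to the rest falls as the charge rises at a fixed temperature. This is a selectivity factor written as a concentration. So I freeze one quantity. In midnight the ratio of ring to the rest is 0.385, and multiplied by the charge it gives 10.0 mM, the half-share charge: the charge at which a flask that has stopped climbing holds as much ring as rest.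

For gamma's 12 mM this gives an expected plateau of 45.5%, and its 6.0 min is longer than the 2.00 min midnight took to stand. Summer, still climbing and so an unfinished figure, gives 3.51 mM, so heat seems to raise the half-share charge and I hold that plateau as a low edge for gamma. Zeta and eta are cooler and may still be climbing, so I choose gamma as the best flask.

The forecast also chooses gamma, saying that “heat and dilution both favour ring”. It gives 31% for zeta (25% to 36%), 7.6% for eta (5% to 12%) and 48% for gamma (38% to 57%). Its gamma stands above my expected plateau.

The flasks give 29.6% in zeta, 7.32% in eta and 33.1% in gamma, so gamma is best, but gamma falls below the forecast's range. The time given holds eta down, as a small part of what is missing there: left ten times as long, eta holds 15.5% in place of 7.32%.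

    starting material + ring → side product (k = 0.242 M⁻¹ s⁻¹, Ea = 52.0 kJ mol⁻¹)
    starting material ⇌ ring (K = 6.00, k = 0.00399 s⁻¹, Ea = 78.0 kJ mol⁻¹, ΔH = −37.0 kJ mol⁻¹)
    2 starting material → open dimer (k = 0.573 M⁻¹ s⁻¹, Ea = 37.0 kJ mol⁻¹)
    crystals ⇌ ring, rate k4*(cs4 - [ring]) while solid is left; crystals form when [ring] > cs4 (solubility = 2.20 mM, k = 0.106 s⁻¹)
    (constants at 20 °C)

Gamma ends 12 points under its expected plateau, yet the same flask read at 1.5 min holds 43.7%, close to that plateau. So the half-share charge describes gamma's early split, and the loss comes later. Part of that loss is due to the back reaction of ring to starting material: the simulated run of gamma without it ends at 58.4% in place of 33.1%. In gamma, starting material reads 6.97% at 3.00 min and 6.86% at 6.00 min.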